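The whole plan hinges on cutting ring B at C6=C7. Ring B (C5–C10) is a bare carbocycle. C6 and C7 are plain methylenes flanked by the methines C5 and C8, so each of these can be given a vinyl group. Ring-closing metathesis then stitches C6 to C7, building ring B in a single operation without making or touching a stereocentre. The metathesis substrate 35 is a monocyclic ring A enone (C2 ketone, C1=C10). It carries the C4 methyl/ester centre, a C5 vinyl group and a C10 side arm made of quaternary C9, C8 with its vinyl group and the silylated C11–C15 chain. Diels–Alder, crotylboration and Ireland–Claisen steps set all five stereocentres beforehand.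

Key step: step 19

Numbering: halimane numbering is used. Ring A is C1–C5 and C10, ring B is C5–C10, the chain is C11–C15, and the methyls are C16 on C13, C17 on C8 and C20 on C9.
Design remark: a [3,3] shift onto C9 always leaves a C11=C12 alkene. That alkene is therefore saturated (step 15) while C6 and C7 are still alcohols, and both vinyl groups are unveiled together in step 17. The C2 ketone travels as its enol silane until step 18, so C5 never bears a formyl group next to an enone.
Stereochemical check: 35, 36 and 38 carry the same configuration, 4S,5S,8R,9S,13R.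
Assumption 1: the cationic oxazaborolidine from diphenylprolinol is taken to be the enantiomer exposing the face of 21 that leads to 4S,5S. A test run fixes which one this is, and the route is written for it.
Assumption 2: 22 is drawn as the formyl-endo adduct (arm cis to CHO). The C10 epimer would pass through the same steps, because C10 becomes sp2 in step 18.

Step 1
Reactants: 1 (E)-3-methylpent-2-en-4-yn-1-ol
Product: 3 (2E,4E)-5-iodo-3-methylpenta-2,4-dien-1-ol, via dienylzirconocene 2 (not isolated)
Conditions: Cp2Zr(H)Cl (2.2 equiv), THF, 0 °C to rt, dark; I2 (1.1 equiv), 0 °C; aqueous work-up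
Reagents that add atoms: iodine, II
Why: Hydrozirconation–iodination: syn addition of Zr–H puts zirconium on the terminal carbon (C1), iodinolysis keeps the E geometry, the C9=C11 alkene is untouched and the zirconium alkoxide is hydrolysed on work-up.

Step 2
Reactants: 3 (2E,4E)-5-iodo-3-methylpenta-2,4-dien-1-ol
Product: 4 (2E,4E)-5-iodo-3-methylpenta-2,4-dienal
Conditions: MnO2 (activated, excess), CH2Cl2, rt
Reagents that add atoms: none
Why: Allylic alcohol oxidation with MnO2 is neutral, so both alkene geometries and the C–I bond should survive.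

Step 3
Reactants: 4 (2E,4E)-5-iodo-3-methylpenta-2,4-dienal; 5 cis-but-2-ene
Product: 8 (3S,4R,5E,7E)-8-iodo-3,6-dimethylocta-1,5,7-trien-4-ol, via crotylborane 6 (not isolated), via borinate 7 (not isolated)
Conditions: 5, n-BuLi, KOt-Bu, THF, −78 to −45 °C; (+)-Ipc2BOMe, −78 °C; BF3·OEt2; 4, −78 °C; NaOH, H2O2, 0 °C to rt
Reagents that add atoms: none
Why: Brown asymmetric crotylboration: the Z-crotylborane reacts through a closed chair, which gives the syn C12/C13 pair, and the isopinocampheyl groups from (−)-α-pinene select the aldehyde face that gives 12R,13S (C4 and C3 of 8).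

Step 4
Reactants: 8 (3S,4R,5E,7E)-8-iodo-3,6-dimethylocta-1,5,7-trien-4-ol
Product: 10 (3S,4R,5E,7E)-8-iodo-3,6-dimethylocta-5,7-diene-1,4-diol, via bis-borane 9 (not isolated)
Conditions: 9-BBN (2.5 equiv), THF, 0 °C to rt; NaOH, H2O2, 0 °C
Reagents that add atoms: hydrogen peroxide, OO
Why: Hydroboration–oxidation: 9-BBN adds anti-Markovnikov to the only monosubstituted alkene, leaves the iododiene alone and does not touch C13.

Step 5
Reactants: 10 (3S,4R,5E,7E)-8-iodo-3,6-dimethylocta-5,7-diene-1,4-diol
Product: 11 (3S,4R,5E,7E)-1-(tert-butyldimethylsilyloxy)-8-iodo-3,6-dimethylocta-5,7-dien-4-ol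
Conditions: TBSCl (1.05 equiv), imidazole, CH2Cl2, 0 °C
Reagents that add atoms: tert-butyldimethylsilyl chloride, CC(C)(C)[Si](C)(C)Cl
Why: Silylation under steric control: the primary C15 hydroxyl reacts far faster than the secondary dienylic C12 hydroxyl.

Step 6
Reactants: 11 (3S,4R,5E,7E)-1-(tert-butyldimethylsilyloxy)-8-iodo-3,6-dimethylocta-5,7-dien-4-ol; 12 tributyl(1-ethoxyvinyl)stannane
Product: 14 (3E,5E,7R,8S)-10-(tert-butyldimethylsilyloxy)-7-hydroxy-5,8-dimethyldeca-3,5-dien-2-one, via ethoxytriene 13 (not isolated)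
Conditions: Pd2(dba)3 (2.5 mol%), AsPh3 (10 mol%), DMF, 40 °C; 0.5 M aq. oxalic acid, THF, 0 °C
Reagents that add atoms: water, O
Why: Stille coupling with retention of alkene geometry brings in C2 and C3 as an acetyl equivalent, the very labile 2-ethoxydiene hydrolyses under acid too mild for the silyl ether, and running it before acylation means zerovalent palladium never meets an allylic ester.

Step 7
Reactants: 14 (3E,5E,7R,8S)-10-(tert-butyldimethylsilyloxy)-7-hydroxy-5,8-dimethyldeca-3,5-dien-2-one; 15 propanoyl chloride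
Product: 16 (3E,5E,7R,8S)-10-(tert-butyldimethylsilyloxy)-5,8-dimethyl-2-oxodeca-3,5-dien-7-yl propanoate
Conditions: pyridine, DMAP (cat.), CH2Cl2, 0 °C
Reagents that add atoms: none
Why: DMAP-catalysed O-acylation installs C7, C8 and C17 with retention at C12.

Step 8
Reactants: 16 (3E,5E,7R,8S)-10-(tert-butyldimethylsilyloxy)-5,8-dimethyl-2-oxodeca-3,5-dien-7-yl propanoate
Product: 17 (3E,5E,7R,8S)-2,10-bis(tert-butyldimethylsilyloxy)-5,8-dimethyldeca-1,3,5-trien-7-yl propanoate
Conditions: TBSOTf (1.2 equiv), Et3N, CH2Cl2, −78 to 0 °C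
Reagents that add atoms: tert-butyldimethylsilyl triflate, CC(C)(C)[Si](C)(C)OS(=O)(=O)C(F)(F)F
Why: Soft enolisation (silyl triflate/amine) of the methyl ketone on its CH3 side gives the 2-silyloxydiene, and the ketone reacts much faster than the ester.

Step 9
Reactants: 18 2,2-dimethoxyacetaldehyde; 19 methyl 2-(triphenylphosphoranylidene)propanoate
Product: 20 methyl (E)-4,4-dimethoxy-2-methylbut-2-enoate
Conditions: CH2Cl2/H2O, rt
Reagents that add atoms: none
Why: Wittig reaction of a stabilised α-methyl ylide, which gives the E-alkene (acetal carbon trans to the ester) needed for the C4/C5 relationship.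

Step 10
Reactants: 20 methyl (E)-4,4-dimethoxy-2-methylbut-2-enoate
Product: 21 methyl (E)-2-methyl-4-oxobut-2-enoate
Conditions: TsOH·H2O (cat.), acetone/H2O, rt
Reagents that add atoms: water, O
Why: Acid-catalysed acetal hydrolysis, in which the ester and the E geometry are not affected.

Step 11
Reactants: 17 (3E,5E,7R,8S)-2,10-bis(tert-butyldimethylsilyloxy)-5,8-dimethyldeca-1,3,5-trien-7-yl propanoate; 21 methyl (E)-2-methyl-4-oxobut-2-enoate
Product: 22 ring A formyl enol silane (4S 5S; CHO on C5 trans to CO2Me on C4 and cis to the arm on C10)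
Conditions: 1-(2-methylphenyl)-3,3-diphenyltetrahydropyrrolo[1,2-c][1,3,2]oxazaborole (20 mol%, of the handedness that gives 4S,5S), HN(SO2CF3)2 (18 mol%), CH2Cl2, −78 °C
Reagents that add atoms: none
Why: Catalytic enantioselective Diels–Alder reaction: the boron cation binds the formyl oxygen, so the free, nucleophilic diene end C3 bonds to the crowded C4 and the substituted C10 to C5 (electronics and sterics agree, and the silyloxy diene is the richer of the two diene units), the E geometry of 21 fixes CHO trans to CO2Me, and the catalyst face-shielding sets 4S,5S.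

Step 12
Reactants: 22 ring A formyl enol silane
Product: 23 ring A hydroxymethyl enol silane (C5-CH2OH)
Conditions: NaBH4, MeOH/THF, −20 °C
Reagents that add atoms: none
Why: Chemoselective borohydride reduction masks the future C5 vinyl group as CH2OH before strong base is used, both esters and the enol silane are inert, and the low temperature holds back C5 epimerisation and lactonisation onto the C4 ester.

Step 13
Reactants: 23 ring A hydroxymethyl enol silane
Product: 27 hydroxy acid (C9 quaternary; C8 bearing methyl and CO2H; E-C11=C12), via TMS ether 24 (not isolated), via silyl ketene acetal 25 (not isolated), via TMS ester 26 (not isolated)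
Conditions: TMSCl, Et3N, THF, 0 °C; added to LiN(i-Pr)2 (1.5 equiv), THF, −78 °C; −78 °C to rt, then 50 °C; 1 M aq. citric acid, THF, 0 °C
Reagents that add atoms: none
Why: Ireland–Claisen rearrangement: LiN(i-Pr)2 in THF without polar cosolvent gives the (E)-silyl ketene acetal 25, and a chair with the C13 chain equatorial on C12 and the ring equatorial on C9 passes the 12R centre across the E-C9=C11 alkene, which sets C9 and C8 as in 38 and leaves an E-C11=C12 alkene.

Step 14
Reactants: 27 hydroxy acid
Product: 29 unsaturated diol (C6-OH and C7-OH), via succinimidyl ester 28 (not isolated)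
Conditions: EDC·HCl, N-hydroxysuccinimide, CH2Cl2, rt; NaBH4, THF/H2O, 0 °C
Reagents that add atoms: none
Why: Active-ester reduction: only the free acid is activated, so borohydride turns C7 into CH2OH while the hindered C4 methyl ester, the alkene and the enol silane stay.

Step 15
Reactants: 29 unsaturated diol
Product: 30 saturated diol (C11-C12 single bond)
Conditions: H2 (1 atm), 5% Pt/C, EtOAc, rt
Reagents that add atoms: none
Why: Heterogeneous hydrogenation of the only disubstituted alkene, in which the flanked trisubstituted enol silane is far slower and platinum is preferred to palladium because it causes less double-bond migration toward C13.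

Step 16
Reactants: 30 saturated diol
Product: 31 dialdehyde (C6 and C7 formyl groups)
Conditions: Dess–Martin periodinane (2.4 equiv), NaHCO3, CH2Cl2, 0 °C to rt
Reagents that add atoms: none
Why: Dess–Martin oxidation under buffered, non-basic conditions converts both primary alcohols at once without enolising C5 or C8.

Step 17
Reactants: 31 dialdehyde
Product: 32 divinyl enol silane
Conditions: Ph3PCH3Br, KN(SiMe3)2, THF, 0 °C; 31, −78 to 0 °C
Reagents that add atoms: methyltriphenylphosphonium bromide, C[P+](c1ccccc1)(c1ccccc1)c1ccccc1.[Br-]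
Why: Twofold Wittig methylenation with the small non-stabilised ylide at low temperature turns both formyl groups into the two vinyl groups, addition should outrun enolisation, and the ester and enol silane are inert.

Step 18
Reactants: 32 divinyl enol silane
Product: 35 ring A enone diene (metathesis substrate; 4S 5S 8R 9S 13R), via selenide 33 (not isolated), via selenoxide 34 (not isolated)
Conditions: PhSeCl (1.0 equiv), CH2Cl2, −78 °C; H2O2 (30%), pyridine, 0 °C to rt
Reagents that add atoms: none
Why: Selenoxide elimination: the enol silane is selenenylated at C1 on the face opposite the arm (syn to H10), far faster than the vinyl groups react at −78 °C, and syn elimination toward C10, the only β-hydrogen, erases that centre and gives the enone without base able to touch C5.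

Step 19
Reactants: 35 ring A enone diene
Product: 36 6,7-didehydro bicyclic enone silyl ether
Conditions: RuCl2(=CHPh)(PCy3)(H2IMes) (second-generation Grubbs catalyst, 5 mol%), 1,4-benzoquinone (20 mol%), CH2Cl2 (2 mM), 40 °C, argon sparge
Reagents that add atoms: none
Why: The ruthenium benzylidene exchanges with one terminal vinyl group, the new alkylidene adds to the other vinyl group within the molecule to give a ruthenacyclobutane, and cycloreversion releases the C6=C7 cyclohexene and Ru=CH2 while ethene is swept out. The closest known reaction type is ring-closing metathesis of allylically branched 1,7-dienes to cyclohexenes. Ring B closes as a six-membered ring through that metallacycle, helped by planar C10 and fully substituted C9, which hold C5 and C8 close. No stereocentre is formed: C4, C5, C8, C9 and C13 are carried in, and the ring alkene can only be cis. The selectivity needed is terminal alkenes over the enone alkene, and it is secured because C1=C10 is trisubstituted, electron-poor and shielded by C9, while high dilution disfavours oligomers. Benzoquinone intercepts ruthenium hydrides that could move a double bond through the doubly allylic C5–H into conjugation.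

Step 20
Reactants: 36 6,7-didehydro bicyclic enone silyl ether
Product: 37 bicyclic enone silyl ether
Conditions: H2 (1 atm), RhCl(PPh3)3 (10 mol%), benzene, rt
Reagents that add atoms: none
Why: Homogeneous hydrogenation saturates the cis-disubstituted C6=C7 alkene, whereas the trisubstituted, electron-poor C1=C10 alkene next to quaternary C9 does not bind the bulky rhodium hydride, and the neutral medium protects C5.

Step 21
Reactants: 37 bicyclic enone silyl ether
Product: 38 methyl (1S,5S,6R,8aS)-5-[(3R)-5-hydroxy-3-methylpentyl]-1,5,6-trimethyl-3-oxo-1,2,3,5,6,7,8,8a-octahydronaphthalene-1-carboxylate (target)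
Conditions: HF·pyridine, pyridine, THF, 0 °C
Reagents that add atoms: none
Why: Fluoride-mediated desilylation in buffered HF·pyridine frees the C15 alcohol under non-basic conditions, so the γ-proton at C5 is not exchanged.

Compound list
1 | (E)-3-methylpent-2-en-4-yn-1-ol | C#C/C(C)=C/CO | starting material
2 | O- and C5-bis(chlorozirconocene) derivative of (2E,4E)-3-methylpenta-2,4-dien-1-ol | Cl[Zr](OC/C=C(C)/C=C/[Zr](Cl)(C1C=CC=C1)C1C=CC=C1)(C1C=CC=C1)C1C=CC=C1 | intermediate
3 | (2E,4E)-5-iodo-3-methylpenta-2,4-dien-1-ol | OC/C=C(C)/C=C/I | intermediate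
4 | (2E,4E)-5-iodo-3-methylpenta-2,4-dienal | O=C/C=C(C)/C=C/I | intermediate
5 | cis-but-2-ene | C/C=C\C | starting material
6 | (Z)-crotyldiisopinocampheylborane, Ipc from (−)-α-pinene | C/C=C\CB([C@H]1C[C@H]2C[C@@H]([C@@H]1C)C2(C)C)[C@H]1C[C@H]2C[C@@H]([C@@H]1C)C2(C)C | intermediate
7 | diisopinocampheylborinate of 8 | I/C=C/C(C)=C/[C@H](OB([C@H]1C[C@H]2C[C@@H]([C@@H]1C)C2(C)C)[C@H]1C[C@H]2C[C@@H]([C@@H]1C)C2(C)C)[C@@H](C)C=C | intermediate
8 | (3S,4R,5E,7E)-8-iodo-3,6-dimethylocta-1,5,7-trien-4-ol | I/C=C/C(C)=C/[C@H](O)[C@@H](C)C=C | intermediate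
9 | C15 9-BBN borane and C12 O-9-BBN borinate of 10 | I/C=C/C(C)=C/[C@H](OB1C2CCCC1CCC2)[C@@H](C)CCB1C2CCCC1CCC2 | intermediate
10 | (3S,4R,5E,7E)-8-iodo-3,6-dimethylocta-5,7-diene-1,4-diol | I/C=C/C(C)=C/[C@H](O)[C@@H](C)CCO | intermediate
11 | (3S,4R,5E,7E)-1-(tert-butyldimethylsilyloxy)-8-iodo-3,6-dimethylocta-5,7-dien-4-ol | I/C=C/C(C)=C/[C@H](O)[C@@H](C)CCO[Si](C)(C)C(C)(C)C | intermediate
12 | tributyl(1-ethoxyvinyl)stannane | C=C(OCC)[Sn](CCCC)(CCCC)CCCC | starting material
13 | (3S,4R,5E,7E)-1-(tert-butyldimethylsilyloxy)-9-ethoxy-3,6-dimethyldeca-5,7,9-trien-4-ol | C=C(OCC)/C=C/C(C)=C/[C@H](O)[C@@H](C)CCO[Si](C)(C)C(C)(C)C | intermediate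
14 | (3E,5E,7R,8S)-10-(tert-butyldimethylsilyloxy)-7-hydroxy-5,8-dimethyldeca-3,5-dien-2-one | CC(=O)/C=C/C(C)=C/[C@H](O)[C@@H](C)CCO[Si](C)(C)C(C)(C)C | intermediate
15 | propanoyl chloride | CCC(=O)Cl | starting material
16 | (3E,5E,7R,8S)-10-(tert-butyldimethylsilyloxy)-5,8-dimethyl-2-oxodeca-3,5-dien-7-yl propanoate | CC(=O)/C=C/C(C)=C/[C@H](OC(=O)CC)[C@@H](C)CCO[Si](C)(C)C(C)(C)C | intermediate
17 | (3E,5E,7R,8S)-2,10-bis(tert-butyldimethylsilyloxy)-5,8-dimethyldeca-1,3,5-trien-7-yl propanoate | C=C(O[Si](C)(C)C(C)(C)C)/C=C/C(C)=C/[C@H](OC(=O)CC)[C@@H](C)CCO[Si](C)(C)C(C)(C)C | intermediate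
18 | 2,2-dimethoxyacetaldehyde | COC(OC)C=O | starting material
19 | methyl 2-(triphenylphosphoranylidene)propanoate | COC(=O)C(C)=P(c1ccccc1)(c1ccccc1)c1ccccc1 | starting material
20 | methyl (E)-4,4-dimethoxy-2-methylbut-2-enoate | COC(=O)/C(C)=C/C(OC)OC | intermediate
21 | methyl (E)-2-methyl-4-oxobut-2-enoate | COC(=O)/C(C)=C/C=O | intermediate
22 | ring A adduct: C4 (S; Me, CO2Me), C5 (S; CHO trans to CO2Me), arm on C10 cis to CHO, C1=C2 enol OTBS; arm = (E)-C9(Me)=C11H–C12(R)(OCOEt)–C13(S)(Me)–CH2CH2OTBS | COC(=O)[C@@]1(C)CC(O[Si](C)(C)C(C)(C)C)=C[C@H](/C(C)=C/[C@H](OC(=O)CC)[C@@H](C)CCO[Si](C)(C)C(C)(C)C)[C@@H]1C=O | intermediate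
23 | as 22 with CH2OH on C5 | COC(=O)[C@@]1(C)CC(O[Si](C)(C)C(C)(C)C)=C[C@H](/C(C)=C/[C@H](OC(=O)CC)[C@@H](C)CCO[Si](C)(C)C(C)(C)C)[C@@H]1CO | intermediate
24 | as 23 with C6–OTMS | COC(=O)[C@@]1(C)CC(O[Si](C)(C)C(C)(C)C)=C[C@H](/C(C)=C/[C@H](OC(=O)CC)[C@@H](C)CCO[Si](C)(C)C(C)(C)C)[C@@H]1CO[Si](C)(C)C | intermediate
25 | as 24 with the propanoate as its (E)-O-trimethylsilyl ketene acetal (C17 methyl cis to the C12 oxygen) | COC(=O)[C@@]1(C)CC(O[Si](C)(C)C(C)(C)C)=C[C@H](/C(C)=C/[C@H](O/C(O[Si](C)(C)C)=C\C)[C@@H](C)CCO[Si](C)(C)C(C)(C)C)[C@@H]1CO[Si](C)(C)C | intermediate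
26 | rearranged TMS ester: C9 (Me, C10, C8, E-C11=C12), C8 (Me, CO2TMS), C6–OTMS | COC(=O)[C@@]1(C)CC(O[Si](C)(C)C(C)(C)C)=C[C@H]([C@@](C)(/C=C/[C@@H](C)CCO[Si](C)(C)C(C)(C)C)[C@H](C)C(=O)O[Si](C)(C)C)[C@@H]1CO[Si](C)(C)C | intermediate
27 | hydroxy acid: as 26 with CO2H on C8 and CH2OH on C5 | COC(=O)[C@@]1(C)CC(O[Si](C)(C)C(C)(C)C)=C[C@H]([C@@](C)(/C=C/[C@@H](C)CCO[Si](C)(C)C(C)(C)C)[C@H](C)C(=O)O)[C@@H]1CO | intermediate
28 | N-succinimidyl ester of 27 | COC(=O)[C@@]1(C)CC(O[Si](C)(C)C(C)(C)C)=C[C@H]([C@@](C)(/C=C/[C@@H](C)CCO[Si](C)(C)C(C)(C)C)[C@H](C)C(=O)ON2C(=O)CCC2=O)[C@@H]1CO | intermediate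
29 | unsaturated diol: CH2OH on C8 and on C5, E-C11=C12 | COC(=O)[C@@]1(C)CC(O[Si](C)(C)C(C)(C)C)=C[C@H]([C@@](C)(/C=C/[C@@H](C)CCO[Si](C)(C)C(C)(C)C)[C@H](C)CO)[C@@H]1CO | intermediate
30 | saturated diol | COC(=O)[C@@]1(C)CC(O[Si](C)(C)C(C)(C)C)=C[C@H]([C@@](C)(CC[C@@H](C)CCO[Si](C)(C)C(C)(C)C)[C@H](C)CO)[C@@H]1CO | intermediate
31 | dialdehyde: CHO on C8 and on C5 | COC(=O)[C@@]1(C)CC(O[Si](C)(C)C(C)(C)C)=C[C@H]([C@@](C)(CC[C@@H](C)CCO[Si](C)(C)C(C)(C)C)[C@H](C)C=O)[C@@H]1C=O | intermediate
32 | divinyl enol silane: vinyl on C8 and on C5 | COC(=O)[C@@]1(C)CC(O[Si](C)(C)C(C)(C)C)=C[C@H]([C@@](C)(CC[C@@H](C)CCO[Si](C)(C)C(C)(C)C)[C@H](C)C=C)[C@@H]1C=C | intermediate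
33 | C2 ketone with PhSe on C1, trans to the arm | COC(=O)[C@@]1(C)CC(=O)[C@@H]([Se]c2ccccc2)[C@H]([C@@](C)(CC[C@@H](C)CCO[Si](C)(C)C(C)(C)C)[C@H](C)C=C)[C@@H]1C=C | intermediate
34 | selenoxide of 33 | COC(=O)[C@@]1(C)CC(=O)[C@@H]([Se](=O)c2ccccc2)[C@H]([C@@](C)(CC[C@@H](C)CCO[Si](C)(C)C(C)(C)C)[C@H](C)C=C)[C@@H]1C=C | intermediate
35 | ring A enone with C5 vinyl group and C10 arm (C9 quaternary, C8 but-3-en-2-yl unit, C15 OTBS); 4S,5S,8R,9S,13R | COC(=O)[C@@]1(C)CC(=O)C=C([C@@H]1C=C)[C@@](C)(CC[C@@H](C)CCO[Si](C)(C)C(C)(C)C)[C@H](C)C=C | intermediate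
36 | 6,7-didehydro target as its TBS ether | COC(=O)[C@@]1(C)CC(=O)C=C2[C@@H]1C=C[C@@H](C)[C@]2(C)CC[C@@H](C)CCO[Si](C)(C)C(C)(C)C | intermediate
37 | target TBS ether | COC(=O)[C@@]1(C)CC(=O)C=C2[C@@H]1CC[C@@H](C)[C@]2(C)CC[C@@H](C)CCO[Si](C)(C)C(C)(C)C | intermediate
38 | methyl (1S,5S,6R,8aS)-5-[(3R)-5-hydroxy-3-methylpentyl]-1,5,6-trimethyl-3-oxo-1,2,3,5,6,7,8,8a-octahydronaphthalene-1-carboxylate | COC(=O)[C@@]1(C)CC(=O)C=C2[C@@H]1CC[C@@H](C)[C@]2(C)CC[C@@H](C)CCO | target

Total step count: 21. Longest linear sequence: 19 (steps 1–8 and 11–21).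

Steps most likely to fail

Step 11. The enol silane may add to the activated formyl group in an aldol sense instead of cycloadding. Facial selectivity may erode for a β,β-disubstituted enal, or the acid catalyst may degrade the triene. The fallback replaces catalyst control by auxiliary control and removes the aldehyde; it sets out from 21 and 17 and returns at 23. Pinnick oxidation of 21 (NaClO2, NaH2PO4, 2-methylbut-2-ene, t-BuOH/H2O) should give (E)-4-methoxy-3-methyl-4-oxobut-2-enoic acid F1. Its mixed pivalic anhydride (PivCl, Et3N, then LiCl) acylates (S)-4-benzyl-1,3-oxazolidin-2-one to give the imide dienophile F2. F2, chelated by Et2AlCl (CH2Cl2, −78 °C) in its s-cis form, should add 17 on the face away from the benzyl group, which leads to 4S,5S in the imide cycloadduct F3. NaBH4 in THF/H2O then cleaves the imide reductively to 23.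

Step 17. The basic ylide may enolise the two hindered α-branched aldehydes. That would open the way to epimerisation at C5 or C8 or to an intramolecular aldol reaction of the 1,6-dialdehyde. The fallback is a two-stage Peterson olefination that separates a non-basic addition from the elimination; it sets out from 31 and returns at 32. Me3SiCH2MgCl with CeCl3 (THF, −78 °C) should add to both formyl groups to give the bis(β-hydroxysilane) F4 as a mixture of carbinol epimers. KH (THF, 0 °C) then triggers syn elimination at both sites to give 32.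

Step 19. Ruthenium may load slowly on two vinyl groups that both sit next to fully substituted carbons. Intermolecular metathesis may take over, or a metal hydride may shift a double bond through C5–H into conjugation with the enone. The fallback keeps the same ring closure but runs it on a substrate without vinylogous acidity; it sets out from 35 and returns at 36. Luche reduction (NaBH4, CeCl3·7H2O, MeOH, −78 °C) should give the C2 allylic alcohol diene F5 (either C2 epimer serves). Ring-closing metathesis with RuCl2(=CHPh)(PCy3)(H2IMes) in CH2Cl2 at 40 °C gives the bicyclic allylic alcohol F6, and MnO2 in CH2Cl2 restores the enone as 36.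

Further compounds
F1 | step 11 | (E)-4-methoxy-3-methyl-4-oxobut-2-enoic acid | COC(=O)/C(C)=C/C(=O)O
F2 | step 11 | methyl (E)-4-[(4S)-4-benzyl-2-oxo-1,3-oxazolidin-3-yl]-2-methyl-4-oxobut-2-enoate | COC(=O)/C(C)=C/C(=O)N1[C@@H](Cc2ccccc2)COC1=O
F3 | step 11 | imide cycloadduct: as 22 with C(=O)-[(4S)-4-benzyl-2-oxo-1,3-oxazolidin-3-yl] on C5 | COC(=O)[C@@]1(C)CC(O[Si](C)(C)C(C)(C)C)=C[C@H](/C(C)=C/[C@H](OC(=O)CC)[C@@H](C)CCO[Si](C)(C)C(C)(C)C)[C@@H]1C(=O)N3[C@@H](Cc4ccccc4)COC3=O
F4 | step 17 | bis(β-hydroxysilane): as 31 with CH(OH)CH2SiMe3 on C5 and on C8, carbinol centres unassigned | COC(=O)[C@@]1(C)CC(O[Si](C)(C)C(C)(C)C)=C[C@H]([C@@](C)(CC[C@@H](C)CCO[Si](C)(C)C(C)(C)C)[C@H](C)C(O)C[Si](C)(C)C)[C@@H]1C(O)C[Si](C)(C)C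
F5 | step 19 | C2 allylic alcohol of 35, C2 unassigned | COC(=O)[C@@]1(C)CC(O)C=C([C@@H]1C=C)[C@@](C)(CC[C@@H](C)CCO[Si](C)(C)C(C)(C)C)[C@H](C)C=C
F6 | step 19 | C2 allylic alcohol of 36, C2 unassigned | COC(=O)[C@@]1(C)CC(O)C=C2[C@@H]1C=C[C@@H](C)[C@]2(C)CC[C@@H](C)CCO[Si](C)(C)C(C)(C)C
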